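**Assumption:** the SMILES is read as (3R,6R,7R,8R,10S,4Z) in germacranolide numbering (trans-6,12-lactone, 8-angelate, 3,10-oxide bridge); C1–C15 labels below use that numbering.

## Retrosynthetic overview

1. Niveusin B ⇐ its 15-O-TBS ether. The 10-membered carbocycle and the bridging THF-hemiketal are opened together at C1–C2 and C10–O, giving an acyclic α-iodo enone (C2) carrying a methallyl group (C1=C10).
2. The ring closure is an iodine-atom-transfer radical 10-endo cyclisation, followed by ketone-assisted solvolysis of the tertiary iodide to the hemiketal.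
3. The iodoketone comes from a (Z)-vinyl iodide (Negishi coupling with 1-ethoxyvinylzinc, then NIS/H2O). The 8-angelate is installed by Mitsunobu inversion.
4. C7–C8 is made by Zn Barbier allylation of 3-methylbut-3-enal with a 5-substituted 3-(bromomethyl)butenolide; C6 controls C7 and C8.
5. The butenolide comes from RCM of a 2-(bromomethyl)acrylate ester. C6 and the 4Z alkene come from asymmetric alkynylation of crotonaldehyde and Red-Al/I2. Ring order: lactone first, then carbocycle and oxide bridge in one step.

## Route

**Step 1**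
Reactants: 1, prop-2-yn-1-ol
Product: 2, tert-butyldimethyl(prop-2-yn-1-yloxy)silane
Conditions: TBSCl, imidazole, CH2Cl2, 0 °C → rt
Reagents that add atoms: TBSCl, C[Si](C)(Cl)C(C)(C)C
Why: Standard silyl ether protection of the future C15 hydroxyl.

**Step 2**
Reactants: 2; 3, (E)-but-2-enal
Product: 4, (2E,4S)-7-(TBS-oxy)hept-2-en-5-yn-4-ol
Conditions: Me2Zn, ProPhenol ligand (10 mol %, antipode chosen to give 4S), Ph3P=O, toluene, 4 °C
Reagents that add atoms: none
Why: Zn–ProPhenol asymmetric alkynylation of an enal (1,2-addition); the catalyst sets the carbinol that becomes C6.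

**Step 3**
Reactants: 4
Product: 5, (2E,4S,5Z)-7-(TBS-oxy)-6-iodohepta-2,5-dien-4-ol
Conditions: Red-Al, THF, 0 °C; EtOAc; then I2, −78 → 0 °C
Reagents that add atoms: iodine, II
Why: Hydroxyl-directed trans-hydroalumination puts H on the proximal and Al (then I) on the distal alkyne carbon, so I is cis to the carbinol carbon; this fixes the future 4Z geometry, and low temperature avoids β-silyloxy elimination.

**Step 4**
Reactants: 5; 6, 2-(bromomethyl)prop-2-enoic acid
Product: 7, (2E,4S,5Z)-7-(TBS-oxy)-6-iodohepta-2,5-dien-4-yl 2-(bromomethyl)prop-2-enoate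
Conditions: DCC, DMAP (5 mol %), CH2Cl2, 0 °C
Reagents that add atoms: none
Why: Steglich esterification under mild, nearly neutral conditions that leave the allylic bromide and the stereocentre untouched.

**Step 5**
Reactants: 7
Product: 8, (5S)-3-(bromomethyl)-5-[(1Z)-3-(TBS-oxy)-2-iodoprop-1-en-1-yl]furan-2(5H)-one
Conditions: Grubbs II (5 mol %), toluene (0.01 M), 80 °C
Reagents that add atoms: none
Why: Ring-closing metathesis between the propenyl group and the acrylate (propene lost) gives the butenolide; the trisubstituted vinyl iodide is inert to metathesis and no base is present to racemise C6.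

**Step 6**
Reactants: 9, 3-methylbut-3-en-1-ol
Product: 10, 3-methylbut-3-enal
Conditions: Dess–Martin periodinane, NaHCO3, CH2Cl2, 0 °C; filtered solution used at once
Reagents that add atoms: none
Why: Buffered Dess–Martin oxidation gives the β,γ-unsaturated aldehyde without isomerisation to the conjugated enal when it is used immediately.

**Step 7**
Reactants: 8; 10 (3 equiv)
Product: 11, (4R,5S)-4-[(1S)-1-hydroxy-3-methylbut-3-en-1-yl]-5-[(1Z)-3-(TBS-oxy)-2-iodoprop-1-en-1-yl]-3-methylideneoxolan-2-one (6,12-lactone, 8α-OH)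
Conditions: Zn dust, THF/sat. aq NH4Cl (5:1), 0 °C → rt
Reagents that add atoms: none
Why: Zn Barbier allylation with allylic transposition; the aldehyde adds to the butenolide face anti to the C6 side chain (C7, trans-lactone), and a chair Zimmerman–Traxler transition state of the ring-locked (E)-allylzinc with the aldehyde chain equatorial gives the 7,8-anti (8S) carbinol and the α-methylene lactone directly.

**Step 8**
Reactants: 11; 12, (Z)-2-methylbut-2-enoic acid (angelic acid)
Product: 13, (1R)-1-{(2S,3R)-2-[(1Z)-3-(TBS-oxy)-2-iodoprop-1-en-1-yl]-4-methylidene-5-oxooxolan-3-yl}-3-methylbut-3-en-1-yl (2Z)-2-methylbut-2-enoate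
Conditions: PPh3, DIAD, toluene, 0 °C → rt
Reagents that add atoms: none
Why: Mitsunobu esterification inverts C8 (8S → 8R) by SN2 attack of angelate, and because the acid is never acyl-activated the Z geometry cannot isomerise to tiglate.

**Step 9**
Reactants: 13; 14, ethyl vinyl ether
Product: 15, (1R)-1-{(2R,3R)-2-[(1Z)-3-ethoxy-2-(TBS-oxymethyl)buta-1,3-dien-1-yl]-4-methylidene-5-oxooxolan-3-yl}-3-methylbut-3-en-1-yl (2Z)-2-methylbut-2-enoate
Conditions: 14, t-BuLi, THF, −78 → 0 °C; ZnCl2; then 13, Pd(PPh3)4 (5 mol %), THF, rt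
Reagents that add atoms: none
Why: Negishi coupling of the vinyl iodide with (1-ethoxyvinyl)zinc chloride proceeds with retention of alkene geometry and tolerates the lactone and ester; it installs C3 and C2.

**Step 10**
Reactants: 15
Product: 16, (1R)-1-{(2R,3R)-2-[(1Z)-4-iodo-2-(TBS-oxymethyl)-3-oxobut-1-en-1-yl]-4-methylidene-5-oxooxolan-3-yl}-3-methylbut-3-en-1-yl (2Z)-2-methylbut-2-enoate
Conditions: NIS (1.05 equiv), THF/H2O (4:1), −20 → 0 °C, dark
Reagents that add atoms: N-iodosuccinimide, O=C1CCC(=O)N1I; water, O
Why: Electrophilic iodination of the enol ether at its terminal carbon followed by hydrolysis of the oxocarbenium ion gives the α-iodo ketone; the enol ether is far more nucleophilic than the other alkenes.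

**Step 11 (key step)**
Reactants: 16
Product: 17, 15-O-TBS-niveusin B (3R,6R,7R,8R,10S,4Z)
Conditions: Et3B (3 × 0.2 equiv), air, NaHCO3, MeCN/H2O (2:1), 2 mM, 25 °C
Reagents that add atoms: water, O
Why: Proposed new method: Et• abstracts iodine to give the electrophilic C2 α-keto radical, which adds 10-endo to the terminal carbon (C1) of the electron-rich 1,1-disubstituted alkene (polarity-matched, whereas the methylene-lactone and angelate alkenes are mismatched, and the Z-enone and trans-lactone pre-organise the chain); the tertiary C10 radical propagates by iodine-atom transfer and the γ-iodo ketone ionises in water with carbonyl participation to the bridged oxocarbenium ion, which is hydrated to the hemiketal, with C10–O expected to form anti to the 8-angelate (10S) and C3 then fixed as R by the cis oxide bridge; the closest known reactions are Et3B/water iodine-atom-transfer endo macrocyclisations of α-iodo carbonyl compounds and atom-transfer carbo-oxygenation (lactonisation) of 1,1-disubstituted alkenes.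

**Step 12**
Reactants: 17
Product: 18, niveusin B
Conditions: HF·pyridine, pyridine/THF, 0 °C → rt
Reagents that add atoms: none
Why: Buffered fluoride desilylation frees the C15 hydroxyl without touching the hemiketal, lactone or angelate.

## Compound list

1 | prop-2-yn-1-ol | C#CCO | starting material
2 | tert-butyldimethyl(prop-2-yn-1-yloxy)silane | C#CCO[Si](C)(C)C(C)(C)C | intermediate
3 | (E)-but-2-enal | C/C=C/C=O | starting material
4 | (2E,4S)-7-(TBS-oxy)hept-2-en-5-yn-4-ol | C/C=C/[C@H](O)C#CCO[Si](C)(C)C(C)(C)C | intermediate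
5 | (2E,4S,5Z)-7-(TBS-oxy)-6-iodohepta-2,5-dien-4-ol | C/C=C/[C@H](O)/C=C(/CO[Si](C)(C)C(C)(C)C)I | intermediate
6 | 2-(bromomethyl)prop-2-enoic acid | C=C(CBr)C(=O)O | starting material
7 | (2E,4S,5Z)-7-(TBS-oxy)-6-iodohepta-2,5-dien-4-yl 2-(bromomethyl)prop-2-enoate | C/C=C/[C@H](OC(=O)C(=C)CBr)/C=C(/CO[Si](C)(C)C(C)(C)C)I | intermediate
8 | (5S)-3-(bromomethyl)-5-[(1Z)-3-(TBS-oxy)-2-iodoprop-1-en-1-yl]furan-2(5H)-one | BrCC1=C[C@@H](/C=C(/CO[Si](C)(C)C(C)(C)C)I)OC1=O | intermediate
9 | 3-methylbut-3-en-1-ol | C=C(C)CCO | starting material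
10 | 3-methylbut-3-enal | C=C(C)CC=O | intermediate
11 | (4R,5S)-4-[(1S)-1-hydroxy-3-methylbut-3-en-1-yl]-5-[(1Z)-3-(TBS-oxy)-2-iodoprop-1-en-1-yl]-3-methylideneoxolan-2-one | C=C1C(=O)O[C@H](/C=C(/CO[Si](C)(C)C(C)(C)C)I)[C@H]1[C@@H](O)CC(C)=C | intermediate
12 | (Z)-2-methylbut-2-enoic acid (angelic acid) | C/C=C(/C)C(=O)O | starting material
13 | 8β-angelate vinyl iodide (C8 inverted to R) | C=C1C(=O)O[C@H](/C=C(/CO[Si](C)(C)C(C)(C)C)I)[C@H]1[C@H](OC(=O)/C(C)=C\C)CC(C)=C | intermediate
14 | ethyl vinyl ether | C=COCC | starting material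
15 | 2-ethoxy-1,3-diene (C3 enol ether) | C=C1C(=O)O[C@H](/C=C(/CO[Si](C)(C)C(C)(C)C)C(OCC)=C)[C@H]1[C@H](OC(=O)/C(C)=C\C)CC(C)=C | intermediate
16 | α-iodo (Z)-enone cyclisation precursor | C=C1C(=O)O[C@H](/C=C(/CO[Si](C)(C)C(C)(C)C)C(=O)CI)[C@H]1[C@H](OC(=O)/C(C)=C\C)CC(C)=C | intermediate
17 | 15-O-TBS-niveusin B | C=C1C(=O)O[C@@H]2/C=C(/CO[Si](C)(C)C(C)(C)C)[C@@]3(O)CC[C@@](C)(C[C@@H](OC(=O)/C(C)=C\C)[C@@H]12)O3 | intermediate
18 | niveusin B | C=C1C(=O)O[C@@H]2/C=C(/CO)[C@@]3(O)CC[C@@](C)(C[C@@H](OC(=O)/C(C)=C\C)[C@@H]12)O3 | target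

## Summary

Total steps: 12. Longest linear sequence: 11 (steps 1–5, 7–12).

Steps most likely to fail:

1. **Step 11.** Competing 8-endo addition of the C2 radical to the methylene lactone, 1,5-H transfer from C6–H, or formation of the C10 epimer. Fallback: swap the roles of the two C–C bonds. Form C1–C2 intermolecularly by the same atom-transfer/hemiketalisation on a simple α-iodo enone and a methallyl partner, then close the 10-membered ring by intramolecular Barbier allylation of the bromomethylbutenolide onto a C8 aldehyde.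
2. **Step 8.** Elimination or low conversion in the Mitsunobu inversion at the hindered C8 carbinol. Fallback: oxidise C8–OH to the ketone, reduce from the less hindered face to the 8β-alcohol, and acylate with retention using the angelic 2,4,6-trichlorobenzoyl mixed anhydride.
3. **Step 5.** Sluggish RCM of the 2-(bromomethyl)acrylate, or erosion of C6. Fallback: oxidise the (Z)-iodo allylic alcohol to the enal, build the lactone by catalytic asymmetric Cr-mediated 2-(alkoxycarbonyl)allylation/lactonisation, and convert the α-methylene lactone to the bromomethylbutenolide by bromination–dehydrobromination.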